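## Retrosynthetic overview

1. The target (prostaglandin E2 1,15-lactone 11-acetate) is opened at the 5Z alkene: a Z-selective ring-closing metathesis of an acyclic diene ester closes the 13-membered lactone last.
2. The diene ester is cut at C12–C13 and C8–C7 in one radical chain step: an alkenyl radical from an (E)-alkenyl iodide adds to (R)-4-acetoxycyclopentenone, and the resulting enoxyl radical is allylated by allyltributylstannane. C11 controls C12, and C12 controls C8.
3. The alkenyl iodide ester comes from (S,E)-1-iodooct-1-en-3-ol and hex-5-enoic acid; the lactone C–O bond is made early as a plain ester, so no macrolactonisation is needed.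
4. The iodo alcohol comes from CBS reduction of (E)-1-iodooct-1-en-3-one, made from hexanoyl chloride and acetylene; the enone comes from (R)-4-hydroxycyclopent-2-en-1-one by acetylation.
5. Ring order: the five-membered ring is bought in; the 13-membered lactone is the only ring formed, in the final step.

Assumption: prostaglandin numbering (C1 = lactone carbonyl, C20 = chain methyl) is used for positions, and the four starting materials are bought, (R)-4-hydroxycyclopent-2-en-1-one in ≥98% ee.

## Route

Step 1
Reactants: 1 hexanoyl chloride; 2 acetylene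
Product: 3 (E)-1-chlorooct-1-en-3-one
Conditions: HC≡CH (bubbled, excess), AlCl3 (1.2 equiv), CH2Cl2, 0 °C to rt; ice/aq. HCl
Reagents that add atoms: none
Why: Kondakov-type Friedel–Crafts acylation of acetylene, in which the acylium/AlCl4 pair adds across the triple bond (C–C, then C–Cl) and the β-chlorovinyl ketone settles as the E isomer; no stereocentre is formed.

Step 2
Reactants: 3 (E)-1-chlorooct-1-en-3-one
Product: 4 (E)-1-iodooct-1-en-3-one
Conditions: NaI (3 equiv), acetone, rt, dark, 16 h
Reagents that add atoms: sodium iodide, [Na+].[I-]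
Why: Conjugate addition–elimination (vinylogous Finkelstein exchange) on the β-chloro enone, driven by precipitation of NaCl from acetone; the thermodynamic E geometry is kept.

Step 3
Reactants: 4 (E)-1-iodooct-1-en-3-one
Product: 6 (S,E)-1-iodooct-1-en-3-ol, via catecholborate ester 5 (not isolated)
Conditions: (R)-2-methyl-CBS-oxazaborolidine (15 mol%), catecholborane (1.8 equiv), toluene, −78 °C; MeOH, then aq. NaOH wash
Reagents that add atoms: none
Why: Corey–Bakshi–Shibata reduction, in which the ketone binds the (R)-oxazaborolidine with the alkenyl group as the large substituent and hydride is delivered to the Re face, setting C15 as S (same sense as for 15-keto prostaglandin enones); borate 5 is hydrolysed on work-up.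

Step 4
Reactants: 6 (S,E)-1-iodooct-1-en-3-ol; 7 hex-5-enoic acid
Product: 8 (S,E)-1-iodooct-1-en-3-yl hex-5-enoate
Conditions: DCC (1.2 equiv), DMAP (10 mol%), CH2Cl2, 0 °C to rt
Reagents that add atoms: none
Why: Steglich esterification through the O-acylisourea/acylpyridinium; the C–O bond of the alcohol is not broken, so C15 stays S and the alkenyl iodide is untouched.

Step 5
Reactants: 9 (R)-4-hydroxycyclopent-2-en-1-one
Product: 10 (R)-4-oxocyclopent-2-en-1-yl acetate
Conditions: Ac2O (1.5 equiv), pyridine (2 equiv), DMAP (5 mol%), CH2Cl2, 0 °C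
Reagents that add atoms: acetic anhydride, CC(=O)OC(C)=O
Why: DMAP-catalysed O-acetylation at 0 °C; the stereocentre (future C11) is not touched and the mild base avoids elimination to cyclopentadienone.

Step 6
Reactants: 8 (S,E)-1-iodooct-1-en-3-yl hex-5-enoate; 10 (R)-4-oxocyclopent-2-en-1-yl acetate
Product: 14 (S,E)-1-[(1R,2R,5R)-5-acetoxy-3-oxo-2-(prop-2-en-1-yl)cyclopentyl]oct-1-en-3-yl hex-5-enoate, via alkenyl radical 11 (not isolated), via enoxyl radical 12 (not isolated), via stannylalkyl radical 13 (not isolated)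
Conditions: 10 (5 equiv, 1.0 M), AIBN (0.2 equiv), degassed PhH, 80 °C; 8 and allyltributylstannane (2 equiv) added together by syringe pump over 8 h; excess 10 recovered
Reagents that add atoms: allyltributylstannane, C=CC[Sn](CCCC)(CCCC)CCCC
Why: Proposed new method: a tin radical chain in which Bu3Sn• abstracts iodine from 8, the σ-alkenyl radical 11 (bonding trans to its branched C15 substituent, so 13E is kept) adds to C3 of enone 10 anti to the 4-acetoxy group, and the electrophilic enoxyl radical 12 is allylated by the electron-rich stannane anti to the new C3 substituent (SH2′; β-scission of 13 returns Bu3Sn•), so C12 and C8 come out trans,trans under neutral conditions that cannot eliminate the β-acetoxy group; high enone and low stannane concentrations steer 11 to the enone; the closest known reactions are the Keck radical allylation and the alkyl iodide/enone/allylstannane three-component radical coupling, here extended to an alkenyl radical.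

Step 7
Reactants: 14 (S,E)-1-[(1R,2R,5R)-5-acetoxy-3-oxo-2-(prop-2-en-1-yl)cyclopentyl]oct-1-en-3-yl hex-5-enoate
Product: 15 prostaglandin E2 1,15-lactone 11-acetate [(5Z,8R,11R,12R,13E,15S)-11-acetoxy-9-oxoprosta-5,13-dien-1,15-olide]
Conditions: cyclometalated Z-selective Grubbs catalyst Ru(=CH-C6H4-2-OiPr)(κ2-NO3)[κ2-C,C-1-(adamant-1-yl)-3-(2,6-diisopropylphenyl)imidazolin-2-ylidene] (7.5 mol%), ClCH2CH2Cl (3 mM), 60 °C, static vacuum, 24 h
Reagents that add atoms: none
Why: Z-selective ring-closing metathesis, in which the cyclometalated ruthenium catalyst forces a side-bound all-syn ruthenacyclobutane so the two terminal alkenes close the 13-membered lactone as the 5Z alkene (ethene removed under vacuum), while the hindered E-disubstituted C13=C14 alkene, the ketone and the esters are not engaged; no stereocentre is touched.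

## Compound list

1 | hexanoyl chloride | CCCCCC(=O)Cl | starting material
2 | acetylene | C#C | starting material
3 | (E)-1-chlorooct-1-en-3-one | CCCCCC(=O)/C=C/Cl | intermediate
4 | (E)-1-iodooct-1-en-3-one | CCCCCC(=O)/C=C/I | intermediate
5 | 2-{[(S,E)-1-iodooct-1-en-3-yl]oxy}-1,3,2-benzodioxaborole (catecholborate ester) | CCCCC[C@@H](/C=C/I)OB1Oc2ccccc2O1 | intermediate
6 | (S,E)-1-iodooct-1-en-3-ol | CCCCC[C@H](O)/C=C/I | intermediate
7 | hex-5-enoic acid | C=CCCCC(=O)O | starting material
8 | (S,E)-1-iodooct-1-en-3-yl hex-5-enoate | CCCCC[C@@H](/C=C/I)OC(=O)CCCC=C | intermediate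
9 | (R)-4-hydroxycyclopent-2-en-1-one | O=C1C=C[C@H](O)C1 | starting material
10 | (R)-4-oxocyclopent-2-en-1-yl acetate | O=C1C=C[C@H](OC(C)=O)C1 | intermediate
11 | (S)-3-(hex-5-enoyloxy)oct-1-en-1-yl radical (σ-alkenyl radical at C13) | CCCCC[C@@H](C=[CH])OC(=O)CCCC=C | intermediate
12 | enoxyl radical (α-keto radical at C8) carrying the 11α-acetoxy and 12β-[(S,E)-3-(hex-5-enoyloxy)oct-1-enyl] groups | CCCCC[C@@H](/C=C/[C@H]1[C@H](OC(C)=O)CC(=O)[CH]1)OC(=O)CCCC=C | intermediate
13 | β-stannylalkyl radical formed by addition of 12 to allyltributylstannane | CCCCC[C@@H](/C=C/[C@H]1[C@H](OC(C)=O)CC(=O)[C@@H]1C[CH]C[Sn](CCCC)(CCCC)CCCC)OC(=O)CCCC=C | intermediate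
14 | (S,E)-1-[(1R,2R,5R)-5-acetoxy-3-oxo-2-(prop-2-en-1-yl)cyclopentyl]oct-1-en-3-yl hex-5-enoate | CCCCC[C@@H](/C=C/[C@H]1[C@H](OC(C)=O)CC(=O)[C@@H]1CC=C)OC(=O)CCCC=C | intermediate
15 | prostaglandin E2 1,15-lactone 11-acetate | CCCCC[C@H]1/C=C/[C@H]2[C@H](OC(C)=O)CC(=O)[C@@H]2C/C=C\CCCC(=O)O1 | target

## Step count and risk

Total step count: 7.
Longest linear sequence: 6 steps (steps 1, 2, 3, 4, 6, 7).

**Step 6 (three-component radical coupling).** Risk: the very reactive alkenyl radical is partly captured by free allylstannane or solvent, and the relay must keep two radicals on different timetables. The fallback sets out from 6, uses 10, and comes back to the route at 15. It tethers the second radical acceptor to the ester, so no free stannane is present and the second C–C bond closes the macrocycle.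
- Hex-5-ynoic acid is hydroxymethylated (n-BuLi 2.2 equiv, paraformaldehyde, THF) to 7-hydroxyhept-5-ynoic acid F1.
- F1 is brominated (PBr3, Et2O, 0 °C) to 7-bromohept-5-ynoic acid F2 and esterified with 6 (DCC, DMAP) to (S,E)-1-iodooct-1-en-3-yl 7-bromohept-5-ynoate F3.
- SN2′ stannylation (Bu3SnLi, CuBr·SMe2, THF, −78 °C) gives the allenylstannane (S,E)-1-iodooct-1-en-3-yl 5-(tributylstannyl)hepta-5,6-dienoate F4.
- Slow addition of F4 to 10 (5 equiv, AIBN, PhH, 80 °C) starts the same chain, but the enoxyl radical now attacks the allene terminus within the molecule and expels Bu3Sn•. This gives the 13-membered cycloalkyne 5,6-didehydroprostaglandin E2 1,15-lactone 11-acetate F5.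
- Lindlar semihydrogenation (H2, Pd on CaCO3 poisoned with Pb(OAc)2, quinoline, EtOAc) gives 15.

**Step 7 (Z-selective ring-closing metathesis).** Risk: incomplete Z control or slow closure of the 13-membered ring. The fallback sets out from 6, uses 10, and comes back to the route at 15. It closes the ring at C5–C6 as an alkyne and sets the Z alkene by semihydrogenation.
- 6 is esterified with hex-5-ynoic acid (DCC, DMAP) to (S,E)-1-iodooct-1-en-3-yl hex-5-ynoate F6.
- The radical coupling of step 6 is run with allenyltributylstannane in place of allyltributylstannane (SH2′ propargyl transfer) to give (S,E)-1-[(1R,2R,5R)-5-acetoxy-3-oxo-2-(prop-2-yn-1-yl)cyclopentyl]oct-1-en-3-yl hex-5-ynoate F7.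
- Ring-closing alkyne metathesis of the terminal diyne (Mo(≡C-C6H4-4-OMe)(OSiPh3)3, MS 5 Å, toluene, high dilution, loss of acetylene) gives the cycloalkyne 5,6-didehydroprostaglandin E2 1,15-lactone 11-acetate F5.
- Lindlar semihydrogenation as above gives 15.

**Step 3 (CBS reduction).** Risk: an enantiomeric excess too low for the later diastereomer separations to absorb. The fallback sets out from 1 and comes back to the route at 6; it also bypasses steps 1 and 2.
- Acyl Sonogashira coupling of 1 with ethynyltrimethylsilane (PdCl2(PPh3)2, CuI, Et3N, THF) gives 1-(trimethylsilyl)oct-1-yn-3-one F8.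
- Noyori transfer hydrogenation (RuCl[(S,S)-TsDPEN](p-cymene), i-PrOH) gives (S)-1-(trimethylsilyl)oct-1-yn-3-ol F9.
- K2CO3/MeOH gives (S)-oct-1-yn-3-ol F10.
- Hydrozirconation–iodination (Cp2Zr(H)Cl 2.2 equiv, THF, then I2) gives 6.

## Further compounds

F1 | step 6 | 7-hydroxyhept-5-ynoic acid | OCC#CCCCC(=O)O
F2 | step 6 | 7-bromohept-5-ynoic acid | BrCC#CCCCC(=O)O
F3 | step 6 | (S,E)-1-iodooct-1-en-3-yl 7-bromohept-5-ynoate | CCCCC[C@@H](/C=C/I)OC(=O)CCCC#CCBr
F4 | step 6 | (S,E)-1-iodooct-1-en-3-yl 5-(tributylstannyl)hepta-5,6-dienoate | CCCCC[C@@H](/C=C/I)OC(=O)CCCC(=C=C)[Sn](CCCC)(CCCC)CCCC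
F5 | step 6 | 5,6-didehydroprostaglandin E2 1,15-lactone 11-acetate | CCCCC[C@H]1/C=C/[C@H]2[C@H](OC(C)=O)CC(=O)[C@@H]2CC#CCCCC(=O)O1
F6 | step 7 | (S,E)-1-iodooct-1-en-3-yl hex-5-ynoate | CCCCC[C@@H](/C=C/I)OC(=O)CCCC#C
F7 | step 7 | (S,E)-1-[(1R,2R,5R)-5-acetoxy-3-oxo-2-(prop-2-yn-1-yl)cyclopentyl]oct-1-en-3-yl hex-5-ynoate | CCCCC[C@@H](/C=C/[C@H]1[C@H](OC(C)=O)CC(=O)[C@@H]1CC#C)OC(=O)CCCC#C
F8 | step 3 | 1-(trimethylsilyl)oct-1-yn-3-one | CCCCCC(=O)C#C[Si](C)(C)C
F9 | step 3 | (S)-1-(trimethylsilyl)oct-1-yn-3-ol | CCCCC[C@H](O)C#C[Si](C)(C)C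
F10 | step 3 | (S)-oct-1-yn-3-ol | CCCCC[C@H](O)C#C
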